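The benzo ring (ring A) of the flavone is built rather than bought. Its contiguous triad C8a (bearing O1), C8 (bearing the carbon arm) and C7 (bearing OMe) maps onto the carbonyl carbon of a vinylketene followed by the two sp carbons of a methyl ynol ether. Heating cyclobut-2-en-1-one 3 with silyl ether 8 of 4-methoxybut-3-yn-1-ol should form C8a–C8 and C7–C6 and close ring A in one pericyclic cascade. This gives phenol 13, with C4a as its only free ortho carbon. Ring C is then annulated through formylation and a phenyl ynone. The two-carbon arm on C8 is oxidised to an acetic acid, whose ester with 2-hydroxy-2-methylpropanal condenses to the butenolide.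

Key step: step 5

Remark: flavone numbering is used (ring A benzo, ring B phenyl, ring C pyranone). The target has no stereocentre. Aldehyde 25 is assumed to be bought; because it is supplied partly as its hemiacetal dimer, it is cracked to the monomer by distillation just before use.

Step 1
Reactants: 1 3-oxocyclobutanecarboxylic acid
Product: 2 3-bromocyclobutanone
Conditions: HgO (red), Br2, MgSO4, CH2Cl2, reflux
Reagents that add atoms: bromine, BrBr
Why: Cristol–Firth variant of the Hunsdiecker reaction, in which the mercury carboxylate is turned by Br2 into an acyl hypobromite that loses CO2 in a radical chain while the remote ketone stays untouched.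

Step 2
Reactants: 2 3-bromocyclobutanone
Product: 3 cyclobut-2-en-1-one
Conditions: n-Bu3N, neat, rt, reduced pressure, distillate collected at −78 °C and stored as a cold toluene solution
Reagents that add atoms: none
Why: E1cB-type dehydrobromination of a β-bromo ketone by a hindered tertiary amine, with the volatile enone swept out of the basic medium before it can polymerise.

Step 3
Reactants: 4 chloroacetaldehyde dimethyl acetal (2-chloro-1,1-dimethoxyethane); 5 ethylene oxide
Product: 7 4-methoxybut-3-yn-1-ol, via lithium methoxyacetylide 6 (not isolated)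
Conditions: LiNEt2 (3.2 equiv, from Et2NH and n-BuLi), THF, 0 °C; then 5 (THF solution), DMPU, −40 °C → rt; sat. aq NaHCO3
Reagents that add atoms: none
Why: Twofold base-induced elimination (HCl, then MeOH) plus deprotonation gives the alkoxyacetylide, and its SN2 opening of the epoxide is promoted by the dipolar cosolvent instead of BF3·OEt2, which the Et2NH and LiOMe in the flask would bind; lithium alkoxides do not propagate epoxide oligomerisation, and the bicarbonate work-up spares the acid-labile ynol ether.

Step 4
Reactants: 7 4-methoxybut-3-yn-1-ol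
Product: 8 tert-butyl[(4-methoxybut-3-yn-1-yl)oxy]dimethylsilane
Conditions: TBSCl, imidazole, CH2Cl2, 0 °C → rt; purification on Et3N-deactivated silica
Reagents that add atoms: tert-butyldimethylsilyl chloride, CC(C)(C)[Si](C)(C)Cl
Why: Standard imidazole-promoted silylation of a primary alcohol under non-acidic conditions, which also removes the hydroxyl group that could otherwise add across the electron-rich triple bond.

Step 5
Reactants: 3 cyclobut-2-en-1-one; 8 tert-butyl[(4-methoxybut-3-yn-1-yl)oxy]dimethylsilane
Product: 13 2-[2-(tert-butyldimethylsilyloxy)ethyl]-3-methoxyphenol, via vinylketene 9 (not isolated), via vinylcyclobutenone 10 (not isolated), via dienylketene 11 (not isolated), via cyclohexadienone 12 (not isolated)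
Conditions: 8 (1.3 equiv), toluene, 85 °C, 3 added by syringe pump, then 110 °C; K2CO3, MeOH, rt
Reagents that add atoms: none
Why: Danheiser benzannulation: conrotatory 4π opening of 3 (C1–C4 bond) gives vinylketene 9, its ketene C=C adds [2+2] to 8 to give 4-vinylcyclobutenone 10, 4π opening of 10 gives dienylketene 11, and 6π electrocyclization followed by tautomerization of dienone 12 gives phenol 13. The closest known reaction type is the cyclobutenone–alkoxyalkyne route to 2-substituted resorcinol monoethers, used here with the unsubstituted cyclobutenone. Ring A is closed by the disrotatory 6π electrocyclization, which joins the ketene carbon (future C8a) to the terminal vinyl carbon (future C4a) after the alkyne has been spliced between former C1 and C2 of 3 as C8 and C7. No stereocentre survives: the one in 10 is transient, and since the opening of 10 is reversible only the isomer of 11 with the vinyl group cis to the ketene is drained off. The selectivity needed is the orientation of the [2+2] step, and the polarisation of the ynol ether secures it, because its nucleophilic β-carbon (the one carrying the silyloxyethyl arm) attacks the electrophilic ketene carbonyl carbon and so places the arm between OH and OMe. Slow addition of 3 to excess 8 limits self-reaction of 3 and 9, the methyl ynol ether has no β-hydrogen for retro-ene loss, and the carbonate/methanol treatment returns any phenol acylated by ketene.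

Step 6
Reactants: 13 2-[2-(tert-butyldimethylsilyloxy)ethyl]-3-methoxyphenol
Product: 15 3-[2-(tert-butyldimethylsilyloxy)ethyl]-2-hydroxy-4-methoxybenzaldehyde, via salicyl alcohol 14 (not isolated)
Conditions: MgCl2 (anhydrous), Et3N, (CH2O)n, MeCN, reflux; cold dilute HCl
Reagents that add atoms: paraformaldehyde (as formaldehyde), C=O
Why: Casnati–Skattebøl ortho-formylation, in which the magnesium phenoxide delivers coordinated formaldehyde only to the ortho carbon (here the single free one, future C4a, also para to OMe) and a second formaldehyde oxidises the salicyl alkoxide by Oppenauer-type hydride transfer.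

Step 7
Reactants: 15 3-[2-(tert-butyldimethylsilyloxy)ethyl]-2-hydroxy-4-methoxybenzaldehyde; 16 phenylacetylene
Product: 18 2-[2-(tert-butyldimethylsilyloxy)ethyl]-6-(1-hydroxy-3-phenylprop-2-yn-1-yl)-3-methoxyphenol (racemic), via lithium phenylacetylide 17 (not isolated)
Conditions: 16, n-BuLi (2.4 equiv each), THF, −78 °C; then 15, −78 → 0 °C; sat. aq NH4Cl; used crude
Reagents that add atoms: none
Why: 1,2-Addition of a lithium acetylide to an aldehyde, with the first equivalent spent on the phenol; the new carbinol centre forms racemic and is erased in step 8.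

Step 8
Reactants: 18 2-[2-(tert-butyldimethylsilyloxy)ethyl]-6-(1-hydroxy-3-phenylprop-2-yn-1-yl)-3-methoxyphenol
Product: 19 1-{3-[2-(tert-butyldimethylsilyloxy)ethyl]-2-hydroxy-4-methoxyphenyl}-3-phenylprop-2-yn-1-one
Conditions: MnO2 (activated, excess), CH2Cl2, rt
Reagents that add atoms: none
Why: Chemoselective MnO2 oxidation of a doubly activated (benzylic and propargylic) alcohol, which leaves the silyl ether and the phenol alone.

Step 9
Reactants: 19 1-{3-[2-(tert-butyldimethylsilyloxy)ethyl]-2-hydroxy-4-methoxyphenyl}-3-phenylprop-2-yn-1-one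
Product: 22 8-(2-hydroxyethyl)-7-methoxy-2-phenyl-4H-chromen-4-one, via enaminone 20 (not isolated), via silyl flavone 21 (not isolated)
Conditions: Et2NH (1.5 equiv), EtOH, 60 °C; then 2 M aq HCl, rt → 40 °C
Reagents that add atoms: none
Why: Aza-Michael addition of Et2NH converts the ynone into enaminone 20, which leaves the phenol only the addition–elimination path at the β-carbon (net 6-endo closure to the flavone, no 5-exo aurone), and the acid added afterwards both completes this exchange and hydrolyses the primary silyl ether.

Step 10
Reactants: 22 8-(2-hydroxyethyl)-7-methoxy-2-phenyl-4H-chromen-4-one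
Product: 24 (7-methoxy-4-oxo-2-phenyl-4H-chromen-8-yl)acetic acid, via arylacetaldehyde 23 (not isolated)
Conditions: TEMPO (2,2,6,6-tetramethylpiperidin-1-oxyl, cat.), NaClO2, NaOCl (cat.), MeCN/phosphate buffer pH 6.7, 35 °C
Reagents that add atoms: sodium chlorite, [Na+].[O-]Cl=O
Why: Anelli-type oxoammonium oxidation to aldehyde 23 coupled to a Pinnick-type chlorite oxidation, a pairing proven on electron-rich 2-arylethanols, in which the trace of NaOCl only restarts the cycle so that ring chlorination and benzylic C–C cleavage are avoided.

Step 11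
Reactants: 24 (7-methoxy-4-oxo-2-phenyl-4H-chromen-8-yl)acetic acid; 25 2-hydroxy-2-methylpropanal
Product: 28 8-(5,5-dimethyl-2-oxo-2,5-dihydrofuran-3-yl)-7-methoxy-2-phenyl-4H-chromen-4-one, via formyl ester 26 (not isolated), via aldol lactone 27 (not isolated)
Conditions: 25 (1.5 equiv), DCC, DMAP (4-(dimethylamino)pyridine), CH2Cl2, 0 °C → rt; then DBU, rt
Reagents that add atoms: none
Why: Steglich esterification of the tertiary hydroxyl group (arylacetic acids acylate tertiary α-hydroxy carbonyl compounds under carbodiimide/DMAP activation) followed by DBU-promoted intramolecular aldol condensation, in which the acidic ArCH2 attacks the neighbouring aldehyde in a five-membered closure and E1cB loss of water erases both transient stereocentres of 27 to give the conjugated butenolide.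

Compound list
1 | 3-oxocyclobutanecarboxylic acid | O=C1CC(C(=O)O)C1 | starting material
2 | 3-bromocyclobutanone | O=C1CC(Br)C1 | intermediate
3 | cyclobut-2-en-1-one | O=C1C=CC1 | intermediate
4 | chloroacetaldehyde dimethyl acetal | COC(CCl)OC | starting material
5 | ethylene oxide | C1CO1 | starting material
6 | lithium methoxyacetylide | [Li]C#COC | intermediate
7 | 4-methoxybut-3-yn-1-ol | COC#CCCO | intermediate
8 | tert-butyl[(4-methoxybut-3-yn-1-yl)oxy]dimethylsilane | COC#CCCO[Si](C)(C)C(C)(C)C | intermediate
9 | buta-1,3-dien-1-one (vinylketene) | C=CC=C=O | intermediate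
10 | 2-[2-(tert-butyldimethylsilyloxy)ethyl]-4-ethenyl-3-methoxycyclobut-2-en-1-one (racemic) | C=CC1C(=O)C(CCO[Si](C)(C)C(C)(C)C)=C1OC | intermediate
11 | (3E)-2-[2-(tert-butyldimethylsilyloxy)ethyl]-3-methoxyhexa-1,3,5-trien-1-one (vinyl cis to the ketene) | C=C\C=C(OC)/C(CCO[Si](C)(C)C(C)(C)C)=C=O | intermediate
12 | 2-[2-(tert-butyldimethylsilyloxy)ethyl]-3-methoxycyclohexa-2,4-dien-1-one | O=C1CC=CC(OC)=C1CCO[Si](C)(C)C(C)(C)C | intermediate
13 | 2-[2-(tert-butyldimethylsilyloxy)ethyl]-3-methoxyphenol | COc1cccc(O)c1CCO[Si](C)(C)C(C)(C)C | intermediate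
14 | 2-[2-(tert-butyldimethylsilyloxy)ethyl]-6-(hydroxymethyl)-3-methoxyphenol (present as its magnesium salt) | COc1ccc(CO)c(O)c1CCO[Si](C)(C)C(C)(C)C | intermediate
15 | 3-[2-(tert-butyldimethylsilyloxy)ethyl]-2-hydroxy-4-methoxybenzaldehyde | COc1ccc(C=O)c(O)c1CCO[Si](C)(C)C(C)(C)C | intermediate
16 | phenylacetylene | C#Cc1ccccc1 | starting material
17 | lithium phenylacetylide | [Li]C#Cc1ccccc1 | intermediate
18 | 2-[2-(tert-butyldimethylsilyloxy)ethyl]-6-(1-hydroxy-3-phenylprop-2-yn-1-yl)-3-methoxyphenol (racemic) | COc1ccc(C(O)C#Cc2ccccc2)c(O)c1CCO[Si](C)(C)C(C)(C)C | intermediate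
19 | 1-{3-[2-(tert-butyldimethylsilyloxy)ethyl]-2-hydroxy-4-methoxyphenyl}-3-phenylprop-2-yn-1-one | COc1ccc(C(=O)C#Cc2ccccc2)c(O)c1CCO[Si](C)(C)C(C)(C)C | intermediate
20 | (E)-1-{3-[2-(tert-butyldimethylsilyloxy)ethyl]-2-hydroxy-4-methoxyphenyl}-3-(diethylamino)-3-phenylprop-2-en-1-one (push–pull alkene, configurationally labile) | CCN(CC)/C(c1ccccc1)=C/C(=O)c1ccc(OC)c(CCO[Si](C)(C)C(C)(C)C)c1O | intermediate
21 | 8-[2-(tert-butyldimethylsilyloxy)ethyl]-7-methoxy-2-phenyl-4H-chromen-4-one | COc1ccc2c(=O)cc(-c3ccccc3)oc2c1CCO[Si](C)(C)C(C)(C)C | intermediate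
22 | 8-(2-hydroxyethyl)-7-methoxy-2-phenyl-4H-chromen-4-one | COc1ccc2c(=O)cc(-c3ccccc3)oc2c1CCO | intermediate
23 | (7-methoxy-4-oxo-2-phenyl-4H-chromen-8-yl)acetaldehyde | COc1ccc2c(=O)cc(-c3ccccc3)oc2c1CC=O | intermediate
24 | (7-methoxy-4-oxo-2-phenyl-4H-chromen-8-yl)acetic acid | COc1ccc2c(=O)cc(-c3ccccc3)oc2c1CC(=O)O | intermediate
25 | 2-hydroxy-2-methylpropanal | CC(C)(O)C=O | starting material
26 | 2-methyl-1-oxopropan-2-yl (7-methoxy-4-oxo-2-phenyl-4H-chromen-8-yl)acetate | COc1ccc2c(=O)cc(-c3ccccc3)oc2c1CC(=O)OC(C)(C)C=O | intermediate
27 | 8-(4-hydroxy-5,5-dimethyl-2-oxotetrahydrofuran-3-yl)-7-methoxy-2-phenyl-4H-chromen-4-one (diastereomer mixture, racemic) | COc1ccc2c(=O)cc(-c3ccccc3)oc2c1C1C(O)C(C)(C)OC1=O | intermediate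
28 | 8-(5,5-dimethyl-2-oxo-2,5-dihydrofuran-3-yl)-7-methoxy-2-phenyl-4H-chromen-4-one (CNP0102581.0) | COc1ccc2c(=O)cc(-c3ccccc3)oc2c1C1=CC(C)(C)OC1=O | target

Total step count: 11. Longest linear sequence: 9 (steps 1–2 or steps 3–4, then steps 5–11).

Steps most likely to fail

Step 5. The unsubstituted enone 3 may be used up by dimerisation or polymerisation faster than it opens to 9 at the temperature the ring opening needs. The ketenes may also acylate the phenol as it forms. The fallback sets out from 8 and comes back to the route at 9. It generates the same vinylketene at room temperature by a photochemical Wolff rearrangement, so no cyclobutenone is ever present.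
- Methyl vinyl ketone is trifluoroacetylated through its kinetic enolate (LiHMDS, CF3CO2CH2CF3, THF, −78 °C) to 1,1,1-trifluorohex-5-ene-2,4-dione F1.
- Detrifluoroacetylative diazo transfer (MsN3, Et3N, H2O, MeCN) then gives 1-diazobut-3-en-2-one F2.
- Irradiation of F2 together with 8 in CH2Cl2 expels nitrogen and releases 9 in the presence of the ynol ether.
- Brief heating in toluene should carry the cascade through 10, 11 and 12 to 13.

Step 11. Three things may go wrong: acylation of the tertiary hydroxyl group may be slow, the hemiacetal hydroxyl groups of dimerised 25 may be acylated instead, and the activated acid may rearrange to an N-acylurea. The fallback sets out from 24 and comes back at 26. It replaces the free hydroxy aldehyde by a stable alkene surrogate and unmasks the aldehyde only after the ester bond exists.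
- 24 is esterified with 2-methylbut-3-en-2-ol (DCC, DMAP, CH2Cl2) to 2-methylbut-3-en-2-yl (7-methoxy-4-oxo-2-phenyl-4H-chromen-8-yl)acetate F3.
- Lemieux–Johnson cleavage (OsO4 cat., NaIO4, 2,6-lutidine, dioxane/H2O) proceeds through 3,4-dihydroxy-2-methylbutan-2-yl (7-methoxy-4-oxo-2-phenyl-4H-chromen-8-yl)acetate F4 to 26.
- The terminal vinyl group should react well ahead of the electron-poor C2=C3 bond of ring C.
- DBU then closes 26 to 28 as in step 11.

Step 3. Without Lewis acid help the aggregated lithium acetylide may open the epoxide sluggishly. The free hydroxy ynol ether may also be lost during isolation, through hydration or through addition of its own hydroxyl group to the triple bond. The fallback sets out from 4 and comes back at 8. It exchanges the epoxide opening for an SN2 alkylation.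
- Acetylide 6 is generated as before and alkylated in THF/HMPA (0 °C → rt) with commercial tert-butyl(2-iodoethoxy)dimethylsilane.
- This delivers 8 directly and bypasses both 7 and step 4.
- No compound outside the list is made (F0).

Further compounds
F1 | step 5 | 1,1,1-trifluorohex-5-ene-2,4-dione | C=CC(=O)CC(=O)C(F)(F)F
F2 | step 5 | 1-diazobut-3-en-2-one | C=CC(=O)C=[N+]=[N-]
F3 | step 11 | 2-methylbut-3-en-2-yl (7-methoxy-4-oxo-2-phenyl-4H-chromen-8-yl)acetate | COc1ccc2c(=O)cc(-c3ccccc3)oc2c1CC(=O)OC(C)(C)C=C
F4 | step 11 | 3,4-dihydroxy-2-methylbutan-2-yl (7-methoxy-4-oxo-2-phenyl-4H-chromen-8-yl)acetate (racemic) | COc1ccc2c(=O)cc(-c3ccccc3)oc2c1CC(=O)OC(C)(C)C(O)CO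
F0 | step 3 | none | none
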